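Everything rests on disconnecting the aryl ether bond O1–C8a of ring C. O1 is at once the phenolic oxygen of the fully substituted ring A and the oxygen of the benzylic stereocentre C2, so C2 can first be set as an (S)-configured secondary alcohol and then joined to a C8a bromide. In one operation, a palladium-catalysed intramolecular O-arylation closes the pyran ring without breaking any bond at C2. The precursor is an open-chain 1,3-diol derivative: ring A carries bromine at C8a and prenyl at C8, the future C4 oxygen is masked as a silyl ether, and only the (S)-carbinol next to the 4-benzyloxyphenyl ring is free.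

Key step: step 6

Remark: commercial LiN(iPr)2 solution is assumed in steps 1–3. The silyloxy-bearing carbon (future C4) is carried as both epimers from step 3 to step 7, because step 8 turns it into the carbonyl carbon.

Step 1
Reactants: 1 5-bromo-1,2,3-trimethoxybenzene; 2 prenyl bromide (1-bromo-3-methylbut-2-ene)
Product: 4 1-bromo-3,4,5-trimethoxy-2-(3-methylbut-2-enyl)benzene, via aryllithium 3 (not isolated)
Conditions: LiN(iPr)2 (1.05 equiv), THF, −78 °C, 1 h; then CuBr·SMe2 (10 mol %), 2 (1.3 equiv), −78 → −20 °C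
Reagents that add atoms: none
Why: Directed ortho-metalation removes the ring hydrogen flanked by Br and OMe, the most acidic position, at −78 °C where the ortho-bromo aryllithium does not yet lose LiBr, and copper-catalysed allylic substitution at the primary carbon of 2 should then give the linear prenyl arene.

Step 2
Reactants: 4 1-bromo-3,4,5-trimethoxy-2-(3-methylbut-2-enyl)benzene
Product: 6 2-bromo-4,5,6-trimethoxy-3-(3-methylbut-2-enyl)benzaldehyde, via aryllithium 5 (not isolated)
Conditions: LiN(iPr)2 (1.2 equiv), THF, −78 °C, 45 min; DMF (3 equiv), −78 → −40 °C; H2O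
Reagents that add atoms: N,N-dimethylformamide, CN(C)C=O
Why: A second directed ortho-metalation removes the only ring hydrogen left, again acidified by the flanking Br and OMe and expected to react faster than the sterically twisted benzylic–allylic CH2 of the prenyl group, and formylation of the aryllithium with DMF (Bouveault aldehyde synthesis) should give the aldehyde on aqueous work-up.

Step 3
Reactants: 6 2-bromo-4,5,6-trimethoxy-3-(3-methylbut-2-enyl)benzaldehyde; 7 4'-benzyloxyacetophenone
Product: 9 (±)-1-[4-(benzyloxy)phenyl]-3-[2-bromo-4,5,6-trimethoxy-3-(3-methylbut-2-enyl)phenyl]-3-hydroxypropan-1-one, via lithium enolate 8 (not isolated)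
Conditions: 7, LiN(iPr)2 (1.05 equiv), THF, −78 °C, 30 min; then 6, −78 °C, 1 h; AcOH quench at −78 °C
Reagents that add atoms: none
Why: Directed aldol addition of the preformed lithium enolate to a non-enolisable aldehyde at −78 °C, with a cold acidic quench against retro-aldol and dehydration; the new carbinol centre (future C4) is deliberately racemic because it is oxidised later.

Step 4
Reactants: 9 (±)-1-[4-(benzyloxy)phenyl]-3-[2-bromo-4,5,6-trimethoxy-3-(3-methylbut-2-enyl)phenyl]-3-hydroxypropan-1-one
Product: 10 (±)-1-[4-(benzyloxy)phenyl]-3-[2-bromo-4,5,6-trimethoxy-3-(3-methylbut-2-enyl)phenyl]-3-[(tert-butyldimethylsilyl)oxy]propan-1-one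
Conditions: TBSOTf (1.3 equiv), 2,6-lutidine (2 equiv), CH2Cl2, −78 → −20 °C
Reagents that add atoms: tert-butyldimethylsilyl trifluoromethanesulfonate, CC(C)(C)[Si](C)(C)OS(=O)(=O)C(F)(F)F
Why: Silylation of the secondary benzylic alcohol with a silyl triflate and a hindered pyridine base is fast even at a crowded carbinol, and it blocks retro-aldol now and any binding of this oxygen to palladium later.

Step 5
Reactants: 10 (±)-1-[4-(benzyloxy)phenyl]-3-[2-bromo-4,5,6-trimethoxy-3-(3-methylbut-2-enyl)phenyl]-3-[(tert-butyldimethylsilyl)oxy]propan-1-one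
Product: 11 (1S,3RS)-1-[4-(benzyloxy)phenyl]-3-[2-bromo-4,5,6-trimethoxy-3-(3-methylbut-2-enyl)phenyl]-3-[(tert-butyldimethylsilyl)oxy]propan-1-ol (free carbinol S, both epimers at the silyloxy carbon)
Conditions: RuCl(p-cymene)[(S,S)-TsDPEN] (2 mol %), HCO2H/Et3N (5:2), DMF, 35 °C
Reagents that add atoms: none
Why: Noyori asymmetric transfer hydrogenation of the aryl ketone, in which the (S,S)-configured ruthenium hydride delivers hydrogen through the usual six-membered, CH/π-organised transition state to give the (S)-carbinol (future C2) under catalyst control, whatever the configuration of the remote silyloxy centre, and leaves the aryl bromide, prenyl alkene and benzyl ether alone.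

Step 6
Reactants: 11 (1S,3RS)-1-[4-(benzyloxy)phenyl]-3-[2-bromo-4,5,6-trimethoxy-3-(3-methylbut-2-enyl)phenyl]-3-[(tert-butyldimethylsilyl)oxy]propan-1-ol
Product: 12 (2S,4RS)-2-[4-(benzyloxy)phenyl]-4-[(tert-butyldimethylsilyl)oxy]-5,6,7-trimethoxy-8-(3-methylbut-2-enyl)chromane
Conditions: Pd(OAc)2 (5 mol %), 2-(di-tert-butylphosphino)-1,1'-binaphthyl (7.5 mol %), Cs2CO3 (1.5 equiv), toluene, 70 °C
Reagents that add atoms: none
Why: Zerovalent palladium carrying one bulky phosphine inserts into the C8a–Br bond, the free (S)-carbinol binds and is deprotonated by Cs2CO3, and C–O reductive elimination from the seven-membered aryl palladium alkoxide releases the chroman. The closest known reaction type is the intramolecular palladium-catalysed etherification of aryl bromides with secondary alcohols (Buchwald–Hartwig-type C–O coupling), which runs with retention at the carbinol carbon. Ring C is closed as a six-membered ring by attack of the chain oxygen on C8a with bromide leaving outside the ring (6-exo with respect to the C–Br bond). No stereocentre is created: C2 keeps its S configuration because only its O–H bond reacts, and C4 stays a mixture of silyl ether epimers. The step needs C–O reductive elimination to outrun β-hydride elimination and needs a single hydroxyl to reach palladium; the di-tert-butyl biaryl phosphine secures the first, and the silyl group on the C4 oxygen secures the second by denying palladium the five-membered benzylic alkoxide chelate that would oxidise C4 and reduce the C8a–Br bond. The weak, insoluble carbonate keeps free alkoxide low, so silyl migration between the two oxygens is not expected.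

Step 7
Reactants: 12 (2S,4RS)-2-[4-(benzyloxy)phenyl]-4-[(tert-butyldimethylsilyl)oxy]-5,6,7-trimethoxy-8-(3-methylbut-2-enyl)chromane
Product: 13 (2S,4RS)-2-[4-(benzyloxy)phenyl]-5,6,7-trimethoxy-8-(3-methylbut-2-enyl)chroman-4-ol
Conditions: tetrabutylammonium fluoride (1.5 equiv), THF, 0 → 40 °C; H2O
Reagents that add atoms: none
Why: Fluoride-mediated desilylation, driven by the strong Si–F bond, frees the C4 hydroxyl; nothing else in 12 is fluoride- or base-labile and C2 is not involved.

Step 8
Reactants: 13 (2S,4RS)-2-[4-(benzyloxy)phenyl]-5,6,7-trimethoxy-8-(3-methylbut-2-enyl)chroman-4-ol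
Product: 14 (2S)-2-[4-(benzyloxy)phenyl]-5,6,7-trimethoxy-8-(3-methylbut-2-enyl)chroman-4-one
Conditions: Dess–Martin periodinane (1.3 equiv), NaHCO3 (3 equiv), CH2Cl2, 0 °C → rt
Reagents that add atoms: none
Why: Dess–Martin oxidation of the secondary benzylic alcohol converges both C4 epimers on one ketone under buffered, near-neutral conditions that should neither touch the prenyl alkene nor open the flavanone ring, so C2 stays S.

Step 9
Reactants: 14 (2S)-2-[4-(benzyloxy)phenyl]-5,6,7-trimethoxy-8-(3-methylbut-2-enyl)chroman-4-one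
Product: 15 (2S)-5-hydroxy-2-(4-hydroxyphenyl)-6,7-dimethoxy-8-(3-methylbut-2-enyl)chroman-4-one (target)
Conditions: BCl3 (4 equiv), C6HMe5 (3 equiv), 2,6-di-tert-butyl-4-methylpyridine (1.2 equiv), CH2Cl2, −78 → −10 °C; H2O
Reagents that add atoms: none
Why: Chelation-controlled demethylation, in which BCl3 bridges the C4 carbonyl and the peri 5-OMe so that chloride removes only that methyl, is combined with BCl3 cleavage of the aryl benzyl ether, where pentamethylbenzene captures the benzyl cation (Friedel–Crafts) and the hindered pyridine traps the proton, so the prenyl alkene, the 6- and 7-methoxy groups and C2 should stay intact at low temperature.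

Compound list
1 | 5-bromo-1,2,3-trimethoxybenzene | COc1cc(Br)cc(OC)c1OC | starting material
2 | prenyl bromide (1-bromo-3-methylbut-2-ene) | CC(C)=CCBr | starting material
3 | (6-bromo-2,3,4-trimethoxyphenyl)lithium | [Li]c1c(Br)cc(OC)c(OC)c1OC | intermediate (not isolated)
4 | 1-bromo-3,4,5-trimethoxy-2-(3-methylbut-2-enyl)benzene | CC(C)=CCc1c(Br)cc(OC)c(OC)c1OC | intermediate
5 | [2-bromo-4,5,6-trimethoxy-3-(3-methylbut-2-enyl)phenyl]lithium | [Li]c1c(Br)c(CC=C(C)C)c(OC)c(OC)c1OC | intermediate (not isolated)
6 | 2-bromo-4,5,6-trimethoxy-3-(3-methylbut-2-enyl)benzaldehyde | O=Cc1c(Br)c(CC=C(C)C)c(OC)c(OC)c1OC | intermediate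
7 | 4'-benzyloxyacetophenone | CC(=O)c1ccc(OCc2ccccc2)cc1 | starting material
8 | lithium enolate of 7, lithium 1-[4-(benzyloxy)phenyl]ethenolate | C=C(O[Li])c1ccc(OCc2ccccc2)cc1 | intermediate (not isolated)
9 | (±)-1-[4-(benzyloxy)phenyl]-3-[2-bromo-4,5,6-trimethoxy-3-(3-methylbut-2-enyl)phenyl]-3-hydroxypropan-1-one | COc1c(OC)c(c(Br)c(CC=C(C)C)c1OC)C(O)CC(=O)c1ccc(OCc2ccccc2)cc1 | intermediate
10 | (±)-1-[4-(benzyloxy)phenyl]-3-[2-bromo-4,5,6-trimethoxy-3-(3-methylbut-2-enyl)phenyl]-3-[(tert-butyldimethylsilyl)oxy]propan-1-one | COc1c(OC)c(c(Br)c(CC=C(C)C)c1OC)C(O[Si](C)(C)C(C)(C)C)CC(=O)c1ccc(OCc2ccccc2)cc1 | intermediate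
11 | (1S,3RS)-1-[4-(benzyloxy)phenyl]-3-[2-bromo-4,5,6-trimethoxy-3-(3-methylbut-2-enyl)phenyl]-3-[(tert-butyldimethylsilyl)oxy]propan-1-ol | COc1c(OC)c(c(Br)c(CC=C(C)C)c1OC)C(O[Si](C)(C)C(C)(C)C)C[C@H](O)c1ccc(OCc2ccccc2)cc1 | intermediate (key-step precursor)
12 | (2S,4RS)-2-[4-(benzyloxy)phenyl]-4-[(tert-butyldimethylsilyl)oxy]-5,6,7-trimethoxy-8-(3-methylbut-2-enyl)chromane | COc1c(OC)c2c(c(CC=C(C)C)c1OC)O[C@H](c1ccc(OCc3ccccc3)cc1)CC2O[Si](C)(C)C(C)(C)C | intermediate (key-step product)
13 | (2S,4RS)-2-[4-(benzyloxy)phenyl]-5,6,7-trimethoxy-8-(3-methylbut-2-enyl)chroman-4-ol | COc1c(OC)c2c(c(CC=C(C)C)c1OC)O[C@H](c1ccc(OCc3ccccc3)cc1)CC2O | intermediate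
14 | (2S)-2-[4-(benzyloxy)phenyl]-5,6,7-trimethoxy-8-(3-methylbut-2-enyl)chroman-4-one | COc1c(OC)c2c(c(CC=C(C)C)c1OC)O[C@H](c1ccc(OCc3ccccc3)cc1)CC2=O | intermediate
15 | (2S)-5-hydroxy-2-(4-hydroxyphenyl)-6,7-dimethoxy-8-(3-methylbut-2-enyl)chroman-4-one | COc1c(O)c2c(c(CC=C(C)C)c1OC)O[C@H](c1ccc(O)cc1)CC2=O | target

Total step count: 9. Longest linear sequence: 9 steps (1 → 15).

Steps most likely to fail

Step 6 (key step). Oxidative addition at the doubly ortho-substituted C8a–Br bond may be slow, and β-hydride elimination from the palladium alkoxide may then reduce the bromide and oxidise the carbinol instead of closing the ring. The fallback forms O1–C2 instead of O1–C8a; it sets out from 10 and returns at 12. Ketone 10 would be reduced with the enantiomeric catalyst RuCl(p-cymene)[(R,R)-TsDPEN] (HCO2H/Et3N) to the (1R)-alcohol F1. Treatment with n-BuLi (2.2 equiv, THF, −78 °C) would give the lithium alkoxide aryllithium F2. Trapping with B(OMe)3 would give the dimethyl boronate F3, and oxidation with H2O2/NaOH would give the phenol F4. Mitsunobu etherification (PPh3, DIAD, THF, 0 °C) would then displace the activated (R)-carbinol by the phenol oxygen with inversion and give (2S)-12.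

Step 2. Removal of the benzylic–allylic prenyl protons may compete with ring metalation, or LiBr may be lost to an aryne before the formyl group is delivered. The fallback reverses the order so that no carbanion is generated next to a prenyl group before formylation; it sets out from 1 and returns at 6. Aryllithium 3 (from 1, as in step 1) would be quenched with DMF to give 6-bromo-2,3,4-trimethoxybenzaldehyde F5. Acetalisation (HC(OMe)3, cat. TsOH, MeOH) would give the dimethyl acetal F6. Deprotonation of its last ring hydrogen (LiN(iPr)2, THF, −78 °C) would give the aryllithium F7, and prenylation with 2 under CuBr·SMe2 catalysis would give the prenylated acetal F8. Mild hydrolysis (pyridinium tosylate, acetone/H2O) would release 6.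

Step 9. The prenyl double bond may be hydrochlorinated or benzylated, or the C2 configuration may erode through Lewis-acid ring opening towards the chalcone. The fallback separates the two deprotections and avoids boron halides; it sets out from 14 and returns at 15. MgI2·OEt2 in THF (60 °C) would cleave only the chelated 5-methyl ether and give (2S)-2-[4-(benzyloxy)phenyl]-5-hydroxy-6,7-dimethoxy-8-(3-methylbut-2-enyl)chroman-4-one F9. Catalytic transfer hydrogenolysis (Pd/C, 1,4-cyclohexadiene, EtOAc/EtOH, rt) would then remove the benzyl ether while sparing the trisubstituted alkene and give 15.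

Further compounds
F1 | step 6 | (1R,3RS)-1-[4-(benzyloxy)phenyl]-3-[2-bromo-4,5,6-trimethoxy-3-(3-methylbut-2-enyl)phenyl]-3-[(tert-butyldimethylsilyl)oxy]propan-1-ol | COc1c(OC)c(c(Br)c(CC=C(C)C)c1OC)C(O[Si](C)(C)C(C)(C)C)C[C@@H](O)c1ccc(OCc2ccccc2)cc1
F2 | step 6 | lithium alkoxide aryllithium from F1 (not isolated) | COc1c(OC)c(c([Li])c(CC=C(C)C)c1OC)C(O[Si](C)(C)C(C)(C)C)C[C@@H](O[Li])c1ccc(OCc2ccccc2)cc1
F3 | step 6 | dimethyl arylboronate, as lithium alkoxide (not isolated) | COc1c(OC)c(c(B(OC)OC)c(CC=C(C)C)c1OC)C(O[Si](C)(C)C(C)(C)C)C[C@@H](O[Li])c1ccc(OCc2ccccc2)cc1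
F4 | step 6 | 2-{(3R)-3-[4-(benzyloxy)phenyl]-1-[(tert-butyldimethylsilyl)oxy]-3-hydroxypropyl}-3,4,5-trimethoxy-6-(3-methylbut-2-enyl)phenol | COc1c(OC)c(c(O)c(CC=C(C)C)c1OC)C(O[Si](C)(C)C(C)(C)C)C[C@@H](O)c1ccc(OCc2ccccc2)cc1
F5 | step 2 | 6-bromo-2,3,4-trimethoxybenzaldehyde | O=Cc1c(Br)cc(OC)c(OC)c1OC
F6 | step 2 | 1-bromo-2-(dimethoxymethyl)-3,4,5-trimethoxybenzene | COC(OC)c1c(Br)cc(OC)c(OC)c1OC
F7 | step 2 | [2-bromo-3-(dimethoxymethyl)-4,5,6-trimethoxyphenyl]lithium (not isolated) | COC(OC)c1c(Br)c([Li])c(OC)c(OC)c1OC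
F8 | step 2 | 2-bromo-1-(dimethoxymethyl)-4,5,6-trimethoxy-3-(3-methylbut-2-enyl)benzene | COC(OC)c1c(Br)c(CC=C(C)C)c(OC)c(OC)c1OC
F9 | step 9 | (2S)-2-[4-(benzyloxy)phenyl]-5-hydroxy-6,7-dimethoxy-8-(3-methylbut-2-enyl)chroman-4-one | COc1c(O)c2c(c(CC=C(C)C)c1OC)O[C@H](c1ccc(OCc3ccccc3)cc1)CC2=O
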